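**Assumption:** the target is taken as the free hydrogen sulfate, as drawn. Aryl sulfates are normally kept as salts, so the route makes the sodium salt and protonates it only in the last operation. Flavone numbering (O1, C2 to C8a, ring B primed) is used for all chromenones.

## Analysis of the target

Hispidulin 7-sulfate is a flavone: a 4H-chromen-4-one (ring A fused to the pyranone ring C) with a 4-hydroxyphenyl ring B on C2. Ring A carries three adjacent oxygens, a free hydroxyl on C5, a methyl ether on C6 and the sulfate monoester on C7; only C8 is unsubstituted. There are no stereocentres, and the only stereochemical element on the way is the geometry of one acyclic alkene. The aryl hydrogen sulfate is the sensitive group: it is cleaved by aqueous acid and by Lewis acids, so it has to come late and be unmasked under neutral conditions. The difficulty is twofold. The 5,6,7-oxygen pattern must be placed unambiguously relative to the ring fusion, excluding the 5,7,8 isomer. The sulfate must then go to O7 and not to O5 or O4', although O7-H and O4'-H are both acidic, unhindered phenols. The strategy rests on the fact that ring A without C2, C3 and C4 is a 3,5-dialkoxy-4-methoxyphenol with a mirror plane through the phenol carbon and the methoxy carbon. Its two ortho carbons are therefore identical, and forming the C4-C4a bond can give only one constitution. Once the C4 carbonyl is in place the symmetry is broken usefully: O5-H is locked in a hydrogen bond to the carbonyl while O7-H stays free.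

## Retrosynthetic reasoning

The last bond cut is the benzyl C-O bond on O4'. Target 19 is traced to sodium salt 17, because hydrogenolysis is neutral and leaves a sulfate monoester anion untouched. The salt 18 formed first is protonated in the same operation.

The S-O7 bond is cut next, leading from 17 to diol 15. No protection is needed on O5, since its hydrogen bond to C4=O makes it inert towards a sulfur trioxide-amine complex, and O4' is still benzylated. This requires the O5 and O7 groups to come off without touching the O4' benzyl ether, so they are chosen as allyl ethers, and 15 is traced to diallyl ether 14 by palladium-catalysed allyl transfer. An all-benzyl ring A would have forced a longer end game through global deprotection and re-differentiation of O7 from O4'.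

Ring C is opened at C4-C4a, taking 14 back to the (Z)-3-aryloxycinnamic acid 12. This bond is chosen because it is the one whose formation on the symmetric ring A has a single outcome. Cutting O1-C8a instead would require an ortho halogen or a C-H oxidation on ring A, and cutting at ring B would give up the convergence. The forward reaction has to acylate ring A rather than ring B and must spare two allyl ethers and one benzyl ether.

The O1-C2 bond of 12 is cut through ester 11 to phenol 6 and ynoate 10. A phenoxide adds to the β-carbon of an arylpropiolate, and addition across the triple bond places the aryloxy group and the carboxyl on the same side, which is the geometry the ring closure needs. The ester is the acceptor, so a saponification (11 to 12) follows.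

Ynoate 10 is cut at the bond that becomes C3-C4, giving alkyne 7 and chloroformate 8, joined through acetylide 9.

Phenol 6 is traced through formate 5 to aldehyde 4, alcohol 3, ester 2 and finally 1; the phenol oxygen arises by peracid oxidation of the aldehyde with aryl migration. Direct C-H functionalisation of a 1,2,3-trioxygenated benzene was rejected for two reasons. Electrophiles attack ortho and para to the ethers, not at the position meta to both. A sterically governed iridium-catalysed borylation would find that position, but it would also attack the alkenes of allyl ethers or the unhindered phenyl C-H bonds of benzyl ethers. Compound 1 already has a carbon at the right position and the central oxygen differentiated as its methyl ether.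

## Alternatives that were turned down

Alternative 1: Ring B is removed entirely by cutting C1'-C2' and C5'-C6'. This leaves the 2-ethynylchromone A2, which already carries the sulfate as its 2,2,2-trichloroethyl diester, and the 1-methoxy-3-silyloxydiene A3. In the forward step the terminal alkyne of A2 takes up A3 in a [4+2] cycloaddition, and the adduct aromatises by loss of the methoxy group and of the silyl group to give A1, one reductive deprotection away from the target.
- For: the sulfate is placed on O7 before any 4'-hydroxyl exists, so the O7/O4' problem never arises. On this point the alternative is stronger than the chosen route, which must carry a benzyl group on O4' to the last step. The regiochemistry is also the favourable one, since the nucleophilic terminus of A3 should bond to the terminal alkyne carbon and put the new oxygen para.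
- Against: the alkyne of A2 is activated only vinylogously through ring C, so the cycloaddition needs forcing thermal conditions. These conditions meet a sulfate diester, a chelated 5-hydroxyl that can take up the silyl group, and an alkynyl chromone that can undergo conjugate addition by the silyl enol ether instead of cycloaddition. A2 itself needs a linear synthesis in which O5, O6 and O7 are differentiated and the alkyne is installed, all with the labile diester on board.
- Comparison: the chosen route brings ring B in as the commercial alkyne 7 and keeps the sulfate for the penultimate step.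

Alternative 2: Three bonds of ring C are cut at once (C4a-C4, C4-C3, O1-C2), giving the iodophenol A5, carbon monoxide A6 and alkyne 7. In the forward step zerovalent palladium, formed from PdCl2(PPh3)2 A7 in a secondary amine, inserts into the C-I bond, takes up A6 and couples with the alkyne to an ortho-hydroxyaryl ynone, which closes to flavone A4.
- For: it is the most convergent plan, uses the same alkyne and the same kind of symmetric phenol, and needs neither carboxylation nor saponification. With methoxymethyl groups on ring A and benzyl on O4' its end game is as short as the one used here, so on step count it is equal or slightly better.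
- Against: the C-I bond of A5 lies between a free hydroxyl and an acetal-protected oxygen on a very electron-rich ring, so oxidative addition and carbonyl insertion are slow. Direct alkynylation without A6 would lead to a 2-arylbenzofuran. The ynone can also close in the five-membered mode to an aurone, which an alkoxy group next to the carbonyl favours. Mono-iodination of the symmetric phenol must stop after one iodine, and a toxic gas under pressure is needed.
- Comparison: the chosen route spends two more steps, but its ring closure is a metal-free electrophilic substitution with only one possible constitution.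

Alternative 3: The O1-C8a bond is cut, leaving the 1,3-diketone A9 with a free C-H at the future C8a. In the forward step PhI(OCOCF3)2 A10 in a fluorinated alcohol oxidises ring A by one electron, the enol oxygen attacks the ring carbon, and a second oxidation with proton loss gives A8.
- For: ring A comes from a cheap 2,3,4-trioxygenated acetophenone in which the acyl group already marks C4a, the diketone is made by standard acyl transfer, and the 4'-pivalate with benzyl ethers on ring A gives a short end game. In raw material cost it is better than the chosen route.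
- Against: the C-H to be substituted is para only to the twisted 6-methoxy group and ortho to the acyl group, so it is not where the positive charge of the radical cation concentrates. The central carbon of the diketone is itself the usual point of attack of trivalent iodine reagents, and benzyl ethers are oxidisable. There is no precedent for this closure on such a substrate, so it would be a method to be developed. The acetophenone also needs three successive selective O-alkylations.
- Comparison: the chosen route uses a known reaction type for ring closure, and its symmetric ring A needs no differentiation before cyclisation.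

Key step: step 8

## Route

Step 1
Reactants: 1 methyl 3,5-dihydroxy-4-methoxybenzoate
Product: 2 methyl 4-methoxy-3,5-bis(prop-2-en-1-yloxy)benzoate
Conditions: allyl bromide (2.5 equiv), K2CO3, DMF, 50 °C
Reagents that add atoms: allyl bromide, C=CCBr
Why: Williamson etherification (SN2) of the two equivalent phenols; the methyl ester and the 4-methoxy group are inert to carbonate in DMF.

Step 2
Reactants: 2 methyl 4-methoxy-3,5-bis(prop-2-en-1-yloxy)benzoate
Product: 3 [4-methoxy-3,5-bis(prop-2-en-1-yloxy)phenyl]methanol
Conditions: LiAlH4, THF, 0 °C to rt; aqueous NaOH work-up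
Reagents that add atoms: none
Why: Hydride reduction of an aryl ester to the benzylic alcohol; aryl allyl ethers and isolated terminal alkenes are not attacked by LiAlH4.

Step 3
Reactants: 3 [4-methoxy-3,5-bis(prop-2-en-1-yloxy)phenyl]methanol
Product: 4 4-methoxy-3,5-bis(prop-2-en-1-yloxy)benzaldehyde
Conditions: activated MnO2, CH2Cl2, rt
Reagents that add atoms: none
Why: Selective oxidation of a benzylic alcohol on MnO2, which stops at the aldehyde and leaves ethers and alkenes alone.

Step 4
Reactants: 4 4-methoxy-3,5-bis(prop-2-en-1-yloxy)benzaldehyde
Product: 6 4-methoxy-3,5-bis(prop-2-en-1-yloxy)phenol, via aryl formate 5 (not isolated)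
Conditions: mCPBA (1.2 equiv), CH2Cl2, 0 °C to rt; aq. NaHCO3 wash; then K2CO3 (cat.), MeOH, rt
Reagents that add atoms: 3-chloroperoxybenzoic acid (mCPBA), OOC(=O)c1cccc(Cl)c1
Why: Baeyer-Villiger (Dakin-type) oxidation in which the electron-rich aryl group with its para methoxy substituent migrates in preference to hydrogen, giving the formate, which is cleaved by methanolysis. The terminal alkenes of the allyl ethers, deactivated by the allylic oxygen, should be epoxidised much more slowly than the aldehyde is oxidised.

Step 5
Reactants: 7 1-(benzyloxy)-4-ethynylbenzene; 8 ethyl chloroformate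
Product: 10 ethyl 3-[4-(benzyloxy)phenyl]prop-2-ynoate, via lithium acetylide 9 (not isolated)
Conditions: n-BuLi, THF, -78 °C; then ClCO2Et, -78 °C to 0 °C
Reagents that add atoms: none
Why: Deprotonation of the terminal alkyne and acylation of the acetylide by the chloroformate (addition-elimination); the benzyl aryl ether is stable to n-BuLi at -78 °C.

Step 6
Reactants: 6 4-methoxy-3,5-bis(prop-2-en-1-yloxy)phenol; 10 ethyl 3-[4-(benzyloxy)phenyl]prop-2-ynoate
Product: 11 ethyl (2Z)-3-[4-(benzyloxy)phenyl]-3-[4-methoxy-3,5-bis(prop-2-en-1-yloxy)phenoxy]prop-2-enoate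
Conditions: K2CO3 (0.5 equiv), DMF, 80 °C
Reagents that add atoms: none
Why: Base-catalysed oxa-Michael addition of the phenoxide to the aryl-bearing β-carbon of the ynoate; under base the oxygen, not a ring carbon, is the nucleophile. Anti addition across the triple bond puts the aryloxy group and the ester on the same side (Z), which also keeps ring B trans to the ester; any E isomer need not be removed because step 8 is expected to be convergent.

Step 7
Reactants: 11 ethyl (2Z)-3-[4-(benzyloxy)phenyl]-3-[4-methoxy-3,5-bis(prop-2-en-1-yloxy)phenoxy]prop-2-enoate
Product: 12 (2Z)-3-[4-(benzyloxy)phenyl]-3-[4-methoxy-3,5-bis(prop-2-en-1-yloxy)phenoxy]prop-2-enoic acid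
Conditions: LiOH·H2O, THF/MeOH/H2O, rt; then 1 M HCl to pH 3, 0 °C
Reagents that add atoms: lithium hydroxide, [Li+].[OH-]
Why: Saponification of the ethyl ester; the β-aryloxy acrylate is a vinylogous carbonate and should survive hydroxide at room temperature and brief cold acidification, while allyl and benzyl ethers are inert.

Step 8
Reactants: 12 (2Z)-3-[4-(benzyloxy)phenyl]-3-[4-methoxy-3,5-bis(prop-2-en-1-yloxy)phenoxy]prop-2-enoic acid
Product: 14 2-[4-(benzyloxy)phenyl]-6-methoxy-5,7-bis(prop-2-en-1-yloxy)-4H-chromen-4-one (5,7-di-O-allyl-4'-O-benzylhispidulin), via mixed trifluoroacetic anhydride 13 (not isolated)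
Conditions: (CF3CO)2O (3 equiv), CH2Cl2, 0 °C to rt
Reagents that add atoms: none
Why: The acid is converted by (CF3CO)2O into mixed anhydride 13, which reacts as an acyl cation stabilised by the β-aryloxy group; its carbon attacks the ring A carbon ortho to the vinyl ether oxygen and proton loss restores the aromatic ring, so the step is an intramolecular Friedel-Crafts acylation forming C4-C4a. The closest known reaction type is the acid-mediated cyclodehydration of 3-aryloxycinnamic acids to flavones, run here with the mild anhydride activation used for Friedel-Crafts closures onto polyalkoxyarenes. Ring C closes in a six-membered mode with the attacked carbonyl outside the new ring (6-exo-trig on the anhydride carbonyl, 6-exo-dig for a free acylium ion). No stereocentre is formed; the Z geometry holds the carboxyl next to ring A, and an E isomer should converge because reversible protonation at the α-carbon of this push-pull alkene allows rotation. The step needs acylation of ring A and not of ring B, and at one position only: the attacked carbon is ortho to two ether oxygens and para to a third, the reachable carbons of ring B are meta to its only oxygen and would close a five-membered indenone, and the two ortho carbons of ring A are identical by symmetry. It also needs the allyl and benzyl ethers to survive, which the absence of a strong Lewis or mineral acid and the low temperature should secure.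

Step 9
Reactants: 14 2-[4-(benzyloxy)phenyl]-6-methoxy-5,7-bis(prop-2-en-1-yloxy)-4H-chromen-4-one
Product: 15 2-[4-(benzyloxy)phenyl]-5,7-dihydroxy-6-methoxy-4H-chromen-4-one (4'-O-benzylhispidulin)
Conditions: Pd(PPh3)4 (5 mol%), morpholine, THF, rt
Reagents that add atoms: none
Why: Tsuji-Trost-type deallylation: zerovalent palladium ionises each aryl allyl ether to a π-allyl complex and the phenoxide, and morpholine captures the allyl group; the benzyl ether, the methyl ether and the flavone core do not react.

Step 10
Reactants: 15 2-[4-(benzyloxy)phenyl]-5,7-dihydroxy-6-methoxy-4H-chromen-4-one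
Product: 17 sodium 2-[4-(benzyloxy)phenyl]-5-hydroxy-6-methoxy-4-oxo-4H-chromen-7-yl sulfate, via pyridinium sulfate salt 16 (not isolated)
Conditions: SO3·pyridine (3 equiv), pyridine, rt to 40 °C; then aq. NaHCO3, C18 chromatography
Reagents that add atoms: sulfur trioxide pyridine complex, O=S(=O)([O-])[n+]1ccccc1; sodium hydrogencarbonate, [Na+].OC([O-])=O
Why: O-Sulfonation of a phenol by a sulfur trioxide-amine complex; O5-H is held in a six-membered hydrogen bond to C4=O and flanked by the 6-methoxy group, and O4' is benzylated, so only O7 should react. Exchange to the sodium salt removes pyridine, which would otherwise inhibit the palladium catalyst of the next step.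

Step 11
Reactants: 17 sodium 2-[4-(benzyloxy)phenyl]-5-hydroxy-6-methoxy-4-oxo-4H-chromen-7-yl sulfate
Product: 19 5-hydroxy-2-(4-hydroxyphenyl)-6-methoxy-4-oxo-4H-chromen-7-yl hydrogen sulfate (hispidulin 7-sulfate), via sodium hispidulin 7-sulfate 18 (not isolated)
Conditions: H2 (1 atm), Pd/C (10 wt%), MeOH/H2O, rt; filter; then HCl (1.0 equiv), H2O, 0 °C, C18 desalting, lyophilisation
Reagents that add atoms: none
Why: Hydrogenolysis of the aryl benzyl ether on palladium under neutral conditions, which a sulfate monoester anion tolerates; the C2-C3 double bond of the flavone, part of a vinylogous ester conjugated to ring B, should resist one atmosphere of hydrogen at room temperature. One equivalent of cold dilute acid then gives the hydrogen sulfate.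

## Compound list

1 | methyl 3,5-dihydroxy-4-methoxybenzoate | COC(=O)c1cc(O)c(OC)c(O)c1 | starting material
2 | methyl 4-methoxy-3,5-bis(prop-2-en-1-yloxy)benzoate | COC(=O)c1cc(OCC=C)c(OC)c(OCC=C)c1 | intermediate
3 | [4-methoxy-3,5-bis(prop-2-en-1-yloxy)phenyl]methanol | OCc1cc(OCC=C)c(OC)c(OCC=C)c1 | intermediate
4 | 4-methoxy-3,5-bis(prop-2-en-1-yloxy)benzaldehyde | O=Cc1cc(OCC=C)c(OC)c(OCC=C)c1 | intermediate
5 | 4-methoxy-3,5-bis(prop-2-en-1-yloxy)phenyl formate | O=COc1cc(OCC=C)c(OC)c(OCC=C)c1 | intermediate
6 | 4-methoxy-3,5-bis(prop-2-en-1-yloxy)phenol | Oc1cc(OCC=C)c(OC)c(OCC=C)c1 | intermediate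
7 | 1-(benzyloxy)-4-ethynylbenzene | C#Cc1ccc(OCc2ccccc2)cc1 | starting material
8 | ethyl chloroformate | CCOC(=O)Cl | starting material
9 | lithium 2-[4-(benzyloxy)phenyl]ethyn-1-ide | [Li]C#Cc1ccc(OCc2ccccc2)cc1 | intermediate
10 | ethyl 3-[4-(benzyloxy)phenyl]prop-2-ynoate | CCOC(=O)C#Cc1ccc(OCc2ccccc2)cc1 | intermediate
11 | ethyl (2Z)-3-[4-(benzyloxy)phenyl]-3-[4-methoxy-3,5-bis(prop-2-en-1-yloxy)phenoxy]prop-2-enoate | CCOC(=O)/C=C(\Oc1cc(OCC=C)c(OC)c(OCC=C)c1)c1ccc(OCc2ccccc2)cc1 | intermediate
12 | (2Z)-3-[4-(benzyloxy)phenyl]-3-[4-methoxy-3,5-bis(prop-2-en-1-yloxy)phenoxy]prop-2-enoic acid | OC(=O)/C=C(\Oc1cc(OCC=C)c(OC)c(OCC=C)c1)c1ccc(OCc2ccccc2)cc1 | intermediate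
13 | (2Z)-3-[4-(benzyloxy)phenyl]-3-[4-methoxy-3,5-bis(prop-2-en-1-yloxy)phenoxy]prop-2-enoic trifluoroacetic anhydride | O=C(/C=C(\Oc1cc(OCC=C)c(OC)c(OCC=C)c1)c1ccc(OCc2ccccc2)cc1)OC(=O)C(F)(F)F | intermediate
14 | 2-[4-(benzyloxy)phenyl]-6-methoxy-5,7-bis(prop-2-en-1-yloxy)-4H-chromen-4-one | COc1c(OCC=C)cc2oc(-c3ccc(OCc4ccccc4)cc3)cc(=O)c2c1OCC=C | intermediate
15 | 2-[4-(benzyloxy)phenyl]-5,7-dihydroxy-6-methoxy-4H-chromen-4-one | COc1c(O)cc2oc(-c3ccc(OCc4ccccc4)cc3)cc(=O)c2c1O | intermediate
16 | pyridinium 2-[4-(benzyloxy)phenyl]-5-hydroxy-6-methoxy-4-oxo-4H-chromen-7-yl sulfate | COc1c(OS(=O)(=O)[O-])cc2oc(-c3ccc(OCc4ccccc4)cc3)cc(=O)c2c1O.c1cc[nH+]cc1 | intermediate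
17 | sodium 2-[4-(benzyloxy)phenyl]-5-hydroxy-6-methoxy-4-oxo-4H-chromen-7-yl sulfate | COc1c(OS(=O)(=O)[O-])cc2oc(-c3ccc(OCc4ccccc4)cc3)cc(=O)c2c1O.[Na+] | intermediate
18 | sodium 5-hydroxy-2-(4-hydroxyphenyl)-6-methoxy-4-oxo-4H-chromen-7-yl sulfate | COc1c(OS(=O)(=O)[O-])cc2oc(-c3ccc(O)cc3)cc(=O)c2c1O.[Na+] | intermediate
19 | 5-hydroxy-2-(4-hydroxyphenyl)-6-methoxy-4-oxo-4H-chromen-7-yl hydrogen sulfate (hispidulin 7-sulfate) | COc1c(OS(=O)(=O)O)cc2oc(-c3ccc(O)cc3)cc(=O)c2c1O | target

## Step count and risks

Total step count: 11. Longest linear sequence: 10 steps (steps 1 to 4 and 6 to 11, from compound 1); step 5 is a one-step side branch.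

**Step 8 (key step).** The acyl cation is stabilised by the β-aryloxy group and may be too weak an electrophile. Intermolecular C-trifluoroacetylation of the very electron-rich ring A or of the α-carbon of the vinyl ether could then compete, or acid could cleave the vinyl ether. Forcing conditions would bring acid-promoted loss or Claisen-type migration of the allyl groups.
Fallback, from phenol 6 back to 14, with the C4-C4a bond made before the O1-C2 bond:
- Magnesium-mediated ortho-formylation of 6 (MgCl2, Et3N, paraformaldehyde, MeCN, reflux) would give 2-hydroxy-5-methoxy-4,6-bis(prop-2-en-1-yloxy)benzaldehyde F1; the two ortho positions are again equivalent.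
- Addition of an excess of lithium acetylide 9 in THF at -78 °C would give racemic 2-{3-[4-(benzyloxy)phenyl]-1-hydroxyprop-2-yn-1-yl}-4-methoxy-3,5-bis(prop-2-en-1-yloxy)phenol F2.
- Oxidation with MnO2 would give 3-[4-(benzyloxy)phenyl]-1-[2-hydroxy-5-methoxy-4,6-bis(prop-2-en-1-yloxy)phenyl]prop-2-yn-1-one F3.
- Heating F3 with Et2NH in EtOH closes the pyranone through the enaminone and so avoids the five-membered aurone mode, returning to the route at 14.

**Step 6.** The donor-substituted ring B lowers the electrophilicity of the β-carbon, so the addition may be sluggish. Ester exchange by the phenoxide and incomplete control of alkene geometry are further possibilities.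
Fallback, from ynoate 10 back to 11, replacing conjugate addition by a copper-catalysed C-O coupling:
- Anti hydroiodination of 10 (NaI, AcOH, 80 °C) would give ethyl (2Z)-3-[4-(benzyloxy)phenyl]-3-iodoprop-2-enoate F4.
- Coupling of F4 with phenol 6 (CuI, N,N-dimethylglycine, Cs2CO3, dioxane, 90 °C) proceeds with retention of alkene geometry and returns to the route at 11.

**Step 4.** The peracid may epoxidise the allyl ethers in competition, or hydrogen instead of aryl may migrate, which would return the carboxylic acid.
Fallback, from ester 2 back to 6, avoiding the aldehyde and the peracid: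
- Addition of MeMgBr (2.2 equiv, THF, 0 °C) to 2 would give 2-[4-methoxy-3,5-bis(prop-2-en-1-yloxy)phenyl]propan-2-ol F5.
- Treatment of F5 with H2O2 and BF3·OEt2 in CH2Cl2 at 0 °C forms the benzylic hydroperoxide, which undergoes Hock-type aryl migration to phenol 6 with loss of the three-carbon fragment.

**Step 10.** Sulfation of the acidic, ortho-substituted 7-hydroxyl may be incomplete, and the polar salt may be lost or desulfated during aqueous chromatography.
Fallback, from diol 15 back to 17, using a neutral, protected sulfate that can be purified on silica: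
- 2,2,2-Trichloroethyl chlorosulfate with Et3N and DMAP in THF would give 2-[4-(benzyloxy)phenyl]-5-hydroxy-6-methoxy-4-oxo-4H-chromen-7-yl 2,2,2-trichloroethyl sulfate F6.
- Reductive cleavage with Zn and HCO2NH4 in MeOH would give ammonium 2-[4-(benzyloxy)phenyl]-5-hydroxy-6-methoxy-4-oxo-4H-chromen-7-yl sulfate F7.
- Exchange with NaHCO3 converts F7 into 17.

**Step 11.** The C2-C3 double bond of ring C may be over-reduced, the catalyst may be inhibited by residual pyridine or sulfur-containing impurities, and the sulfate may be hydrolysed during protonation.
Fallback, from diol 15 to target 19, with non-reductive debenzylation before sulfation and O7 re-differentiated through acetates: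
- BCl3 with pentamethylbenzene in CH2Cl2 at -78 °C would give hispidulin F8.
- Ac2O, pyridine and DMAP would give hispidulin 5,7,4'-triacetate F9.
- PhSH and imidazole in NMP at 0 °C should remove the 7-acetate selectively, whose phenoxide is the best leaving group, giving 5,4'-di-O-acetylhispidulin F10.
- SO3·pyridine would give pyridinium 5,4'-di-O-acetylhispidulin 7-sulfate F11.
- NH3 in MeOH would cleave both acetates to ammonium hispidulin 7-sulfate F12.
- One equivalent of cold HCl with C18 desalting gives 19.

## Further compounds

F1 | step 8 | 2-hydroxy-5-methoxy-4,6-bis(prop-2-en-1-yloxy)benzaldehyde | O=Cc1c(O)cc(OCC=C)c(OC)c1OCC=C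
F2 | step 8 | 2-{3-[4-(benzyloxy)phenyl]-1-hydroxyprop-2-yn-1-yl}-4-methoxy-3,5-bis(prop-2-en-1-yloxy)phenol (racemic) | OC(C#Cc1ccc(OCc2ccccc2)cc1)c1c(O)cc(OCC=C)c(OC)c1OCC=C
F3 | step 8 | 3-[4-(benzyloxy)phenyl]-1-[2-hydroxy-5-methoxy-4,6-bis(prop-2-en-1-yloxy)phenyl]prop-2-yn-1-one | O=C(C#Cc1ccc(OCc2ccccc2)cc1)c1c(O)cc(OCC=C)c(OC)c1OCC=C
F4 | step 6 | ethyl (2Z)-3-[4-(benzyloxy)phenyl]-3-iodoprop-2-enoate | CCOC(=O)/C=C(\I)c1ccc(OCc2ccccc2)cc1
F5 | step 4 | 2-[4-methoxy-3,5-bis(prop-2-en-1-yloxy)phenyl]propan-2-ol | CC(C)(O)c1cc(OCC=C)c(OC)c(OCC=C)c1
F6 | step 10 | 2-[4-(benzyloxy)phenyl]-5-hydroxy-6-methoxy-4-oxo-4H-chromen-7-yl 2,2,2-trichloroethyl sulfate | COc1c(OS(=O)(=O)OCC(Cl)(Cl)Cl)cc2oc(-c3ccc(OCc4ccccc4)cc3)cc(=O)c2c1O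
F7 | step 10 | ammonium 2-[4-(benzyloxy)phenyl]-5-hydroxy-6-methoxy-4-oxo-4H-chromen-7-yl sulfate | COc1c(OS(=O)(=O)[O-])cc2oc(-c3ccc(OCc4ccccc4)cc3)cc(=O)c2c1O.[NH4+]
F8 | step 11 | hispidulin (5,7-dihydroxy-2-(4-hydroxyphenyl)-6-methoxy-4H-chromen-4-one) | COc1c(O)cc2oc(-c3ccc(O)cc3)cc(=O)c2c1O
F9 | step 11 | hispidulin 5,7,4'-triacetate | COc1c(OC(C)=O)cc2oc(-c3ccc(OC(C)=O)cc3)cc(=O)c2c1OC(C)=O
F10 | step 11 | 5,4'-di-O-acetylhispidulin | COc1c(O)cc2oc(-c3ccc(OC(C)=O)cc3)cc(=O)c2c1OC(C)=O
F11 | step 11 | pyridinium 5,4'-di-O-acetylhispidulin 7-sulfate | COc1c(OS(=O)(=O)[O-])cc2oc(-c3ccc(OC(C)=O)cc3)cc(=O)c2c1OC(C)=O.c1cc[nH+]cc1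
F12 | step 11 | ammonium hispidulin 7-sulfate | COc1c(OS(=O)(=O)[O-])cc2oc(-c3ccc(O)cc3)cc(=O)c2c1O.[NH4+]
A1 | alternative 1 | hispidulin 7-(2,2,2-trichloroethyl sulfate) | COc1c(OS(=O)(=O)OCC(Cl)(Cl)Cl)cc2oc(-c3ccc(O)cc3)cc(=O)c2c1O
A2 | alternative 1 | 2-ethynyl-5-hydroxy-6-methoxy-4-oxo-4H-chromen-7-yl 2,2,2-trichloroethyl sulfate | COc1c(OS(=O)(=O)OCC(Cl)(Cl)Cl)cc2oc(C#C)cc(=O)c2c1O
A3 | alternative 1 | (E)-1-methoxy-3-(trimethylsilyloxy)buta-1,3-diene | CO/C=C/C(=C)O[Si](C)(C)C
A4 | alternative 2 | 4'-O-benzyl-5,7-bis-O-(methoxymethyl)hispidulin | COCOc1cc2oc(-c3ccc(OCc4ccccc4)cc3)cc(=O)c2c(OCOC)c1OC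
A5 | alternative 2 | 2-iodo-4-methoxy-3,5-bis(methoxymethoxy)phenol | COCOc1cc(O)c(I)c(OCOC)c1OC
A6 | alternative 2 | carbon monoxide | [C-]#[O+]
A7 | alternative 2 | PdCl2(PPh3)2, dichlorobis(triphenylphosphine)palladium | Cl[Pd](Cl)([P](c1ccccc1)(c1ccccc1)c1ccccc1)[P](c1ccccc1)(c1ccccc1)c1ccccc1
A8 | alternative 3 | 5,7-di-O-benzyl-4'-O-pivaloylhispidulin | COc1c(OCc2ccccc2)cc2oc(-c3ccc(OC(=O)C(C)(C)C)cc3)cc(=O)c2c1OCc1ccccc1
A9 | alternative 3 | 1-[2,4-bis(benzyloxy)-3-methoxyphenyl]-3-[4-(2,2-dimethylpropanoyloxy)phenyl]propane-1,3-dione | COc1c(OCc2ccccc2)ccc(C(=O)CC(=O)c2ccc(OC(=O)C(C)(C)C)cc2)c1OCc1ccccc1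
A10 | alternative 3 | PhI(OCOCF3)2, [bis(trifluoroacetoxy)iodo]benzene | O=C(OI(OC(=O)C(F)(F)F)c1ccccc1)C(F)(F)F
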